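**Plan**

- Retrosynthesis: the two pyran O1–C6 ether bonds are cut first, then the two C–C bonds joining cyclopentane C2 to pyran C2. This leaves two molecules of an isopropenylcyclopentanone and a C14 (Z,Z)-dienedial, which is cut further at C2–C3/C10–C11 (Claisen) and C4–C5/C8–C9 (vinyl-metal addition to succinaldehyde).
- Enabling feature: in each half, cyclopentane C1 (oxygen-bearing), cyclopentane C2 and pyran C2 (oxygen-bearing) form a 1,3-dioxygenated triad. The cyclopentane ring bond at C2 lies anti to the pyran oxygen, which is the pattern left by an anti-aldol between a cyclopentanone enolate and an aldehyde; the C2 axis allows both triads to be made in one operation.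
- Forward: ketone 5 (3 steps) and dialdehyde 15 (5 steps) are joined by a two-directional boron aldol that closes no ring. The two ring ketones are then reduced, and both pyran rings are closed last, together, by O-alkylation.
- Stereochemistry: the isopropenyl centre comes from a lipase resolution. The aldol sets four centres (ring-enforced (E)-enol borinate plus chair gives anti; the isopropenyl centre selects the face). Chelate-controlled hydride addition sets the two ring carbinols, and both (Z)-alkenes come from the chair of a Johnson–Claisen rearrangement.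

Key step: step 9

Assumption: the lipase is taken to follow the usual empirical model for secondary carbinols with this trans-2-alkenylcyclopentanol, so the (1R,2S)-enantiomer is acylated and the wanted (1S,2R)-alcohol is recovered; if the preference proved opposite, the acetate fraction would be saponified and used instead.

**Route**

Step 1
Reactants: 1 cyclopentene oxide; 2 isopropenylmagnesium bromide
Product: 3 (±)-trans-2-(prop-1-en-2-yl)cyclopentan-1-ol
Conditions: CuI (10 mol %), THF, −30 → 0 °C; then aq NH4Cl
Reagents that add atoms: isopropenylmagnesium bromide (2), C=C(C)[Mg]Br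
Why: Copper-catalysed Grignard opening of the meso epoxide is an SN2 process with inversion at the attacked carbon, so only the trans carbinol should form, as the racemate.

Step 2
Reactants: 3 (±)-trans-2-(prop-1-en-2-yl)cyclopentan-1-ol
Product: 4 (1S,2R)-2-(prop-1-en-2-yl)cyclopentan-1-ol
Conditions: immobilised Burkholderia cepacia lipase, vinyl acetate, t-BuOMe, 30 °C, run past half conversion; chromatography
Reagents that add atoms: none
Why: Lipase-catalysed kinetic resolution by irreversible transesterification should acylate the (1R)-carbinol faster, so that past half conversion the unreacted (1S,2R)-alcohol remains in high enantiomeric purity and is separated from the acetate.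

Step 3
Reactants: 4 (1S,2R)-2-(prop-1-en-2-yl)cyclopentan-1-ol
Product: 5 (R)-2-(prop-1-en-2-yl)cyclopentan-1-one
Conditions: Dess–Martin periodinane, NaHCO3, CH2Cl2, 0 °C; used at once
Reagents that add atoms: none
Why: Dess–Martin oxidation under bicarbonate buffering works at near-neutral pH and low temperature, so the doubly activated α-methine should not epimerise and the alkene should not move into conjugation.

Step 4
Reactants: 6 2-bromoprop-2-en-1-ol
Product: 7 2-bromoallyl 4-methoxybenzyl ether
Conditions: NaH, 4-methoxybenzyl chloride, n-Bu4NI (cat.), THF/DMF, 0 °C → rt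
Reagents that add atoms: 4-methoxybenzyl chloride, COc1ccc(CCl)cc1
Why: Williamson etherification of the primary alkoxide with a benzylic chloride, the vinyl bromide being inert to NaH at this temperature.

Step 5
Reactants: 8 2,5-dimethoxytetrahydrofuran
Product: 9 succinaldehyde
Conditions: H2O, 90 °C; then distillation, used freshly
Reagents that add atoms: water, O
Why: Hydrolysis of the cyclic bis(methyl acetal) in hot water is the standard preparation of succinaldehyde, and fresh distillation limits oligomerisation.

Step 6
Reactants: 7 2-bromoallyl 4-methoxybenzyl ether (2.5 equiv); 9 succinaldehyde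
Product: 11 bis(PMB-oxymethyl)octadienediol (dl/meso mixture), via 2-lithioallyl PMB ether 10 (not isolated)
Conditions: t-BuLi (2 equiv per bromide), Et2O, −78 °C; then 9, −78 → −40 °C; then aq NH4Cl
Reagents that add atoms: none
Why: Bromine–lithium exchange gives the 2-lithioallyl ether, which adds 1,2 to both formyl groups; the two carbinol centres form without control, which is immaterial because step 7 erases both.

Step 7
Reactants: 11 bis(PMB-oxymethyl)octadienediol; 12 triethyl orthoacetate
Product: 14 (4Z,8Z)-diester, via bis(ketene acetal) 13 (not isolated)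
Conditions: MeC(OEt)3 (excess), EtCO2H (cat.), 140 °C, EtOH distilled off
Reagents that add atoms: triethyl orthoacetate (12), CCOC(C)(OCC)OCC
Why: Two Johnson–Claisen [3,3] rearrangements run through chairs with the carbinol substituent equatorial, so the central chain ends trans to the new CH2CH2CO2Et arm and cis to CH2OPMB, which is the (Z) descriptor at both trisubstituted alkenes.

Step 8
Reactants: 14 (4Z,8Z)-diester
Product: 15 (4Z,8Z)-4,9-bis(PMB-oxymethyl)dodeca-4,8-dienedial
Conditions: i-Bu2AlH (2.2 equiv), CH2Cl2, −78 °C; MeOH, then aq KNaC4H4O6 (potassium sodium tartrate)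
Reagents that add atoms: none
Why: Partial ester reduction by i-Bu2AlH at −78 °C stops at the aluminium hemiacetal, which releases the aldehyde only on work-up, while PMB ethers and isolated alkenes are inert.

Step 9
Reactants: 5 (R)-2-(prop-1-en-2-yl)cyclopentan-1-one (2.5 equiv); 15 (4Z,8Z)-dienedial
Product: 18 C2-symmetric bis(anti-aldol) diketone, via (E)-enol dicyclohexylborinate 16 (not isolated), via bis(dicyclohexylboron aldolate) 17 (not isolated)
Conditions: Cy2BCl (2.7 equiv), Et3N (3.0 equiv), Et2O, −78 → 0 °C; then 15, −78 → −20 °C; then MeOH, pH 7 buffer (NaH2PO4/Na2HPO4), H2O2, 0 °C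
Reagents that add atoms: none
Why: Cy2BCl complexes the ketone and Et3N removes a proton from the unbranched α-methylene, the ring forcing the (E)-enol borinate 16; each formyl group of 15 then binds boron and the C–C bond forms through a closed Zimmerman–Traxler chair with the aldehyde chain equatorial, which is the established dicyclohexylboron anti-aldol of cyclic ketones, here run at both ends of a dialdehyde. No ring is closed; the two bonds formed join cyclopentane C2 to the future pyran C2 on each side. Each carbinol centre (R) follows from the enolate geometry and the chair (anti); each new ring centre (R) follows from bonding on the enolate face away from the isopropenyl group on the neighbouring sp3 carbon, where the boron and its cyclohexyl ligands would otherwise clash with it, so the new branch is trans to isopropenyl. The step needs enolisation away from the allylic methine (expected from the bulk of the reagent pair under kinetic control, which leaves the existing centre untouched), anti simple selectivity (secured by the ring-enforced enolate geometry) and facial selectivity (secured only by the isopropenyl stereocentre, the weakest element). Because the ketone is a single enantiomer and the two termini react independently, a wrong-face event at one end should give an unsymmetrical, separable by-product next to the C2-symmetric adduct.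

Step 10
Reactants: 18 C2-symmetric bis(anti-aldol) diketone
Product: 20 bis(PMB ether) tetraol, via bis(diethylboron chelate) 19 (not isolated)
Conditions: Et2BOMe (2.4 equiv), THF/MeOH 4:1, −78 °C; NaBH4, −78 °C; then pH 7 buffer (NaH2PO4/Na2HPO4), H2O2, 0 °C
Reagents that add atoms: none
Why: Narasaka–Prasad reduction: diethylboron bridges the aldol oxygen and the ketone oxygen in a six-membered chelate with the side chain and the ring methylene both pseudo-equatorial, and external hydride adds axially from the side-chain face, which is also the face opposite isopropenyl, so each new ring carbinol (S) should be 1,3-syn to the aldol hydroxyl, trans to the side chain and cis to isopropenyl.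

Step 11
Reactants: 20 bis(PMB ether) tetraol
Product: 21 hexaol
Conditions: DDQ (2.6 equiv), CH2Cl2/pH 7 buffer (NaH2PO4/Na2HPO4), 0 °C
Reagents that add atoms: none
Why: Oxidative PMB cleavage by DDQ proceeds via the benzylic oxocarbenium ion, which water hydrolyses, and under buffered conditions at 0 °C the secondary carbinols, the isolated alkenes and the released unactivated allylic carbinols should not be oxidised.

Step 12
Reactants: 21 hexaol
Product: 22 bis(allylic chloride) tetraol
Conditions: N-chlorosuccinimide, Me2S, CH2Cl2, −20 °C (reagent pre-formed); then 21 in THF, −20 → 0 °C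
Reagents that add atoms: N-chlorosuccinimide, O=C1CCC(=O)N1Cl
Why: Corey–Kim halogenation converts only allylic carbinols into chlorides, by chloride attack on the alkoxysulfonium ion, whereas the saturated secondary alkoxysulfonium ions do not collapse at this temperature and return the carbinols on aqueous work-up, and SN2 at the primary carbon keeps the alkene geometry.

Step 13
Reactants: 22 bis(allylic chloride) tetraol
Product: 23 testudinariol A
Conditions: NaH (6 equiv), THF, 0 °C → rt
Reagents that add atoms: none
Why: Intramolecular Williamson etherification: each aldol alkoxide closes a six-membered ring by 6-exo-tet SN2 at the primary allylic carbon (the ring alkoxide could only form an eight-membered ring), so the C–O bond at pyran C2 is never broken and its configuration and the alkene geometry are retained.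

**Compound list**

1 | cyclopentene oxide (6-oxabicyclo[3.1.0]hexane) | C1CC2OC2C1 | starting material
2 | isopropenylmagnesium bromide, CH2=C(CH3)MgBr | C=C(C)[Mg]Br | starting material
3 | (±)-trans-2-(prop-1-en-2-yl)cyclopentan-1-ol (racemate, 1S*,2R*; one enantiomer drawn) | C=C(C)[C@H]1CCC[C@@H]1O | intermediate
4 | (1S,2R)-2-(prop-1-en-2-yl)cyclopentan-1-ol (OH trans to isopropenyl) | C=C(C)[C@H]1CCC[C@@H]1O | intermediate
5 | (R)-2-(prop-1-en-2-yl)cyclopentan-1-one | C=C(C)[C@H]1CCCC1=O | intermediate
6 | 2-bromoprop-2-en-1-ol | C=C(Br)CO | starting material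
7 | 1-{[(2-bromoprop-2-en-1-yl)oxy]methyl}-4-methoxybenzene (2-bromoallyl PMB ether) | C=C(Br)COCc1ccc(OC)cc1 | intermediate
8 | 2,5-dimethoxytetrahydrofuran | COC1CCC(OC)O1 | starting material
9 | succinaldehyde (butanedial) | O=CCCC=O | intermediate
10 | {3-[(4-methoxybenzyl)oxy]prop-1-en-2-yl}lithium (2-lithioallyl PMB ether) | [Li]C(=C)COCc1ccc(OC)cc1 | intermediate (not isolated)
11 | 2,7-bis{[(4-methoxybenzyl)oxy]methyl}octa-1,7-diene-3,6-diol (dl/meso mixture) | C=C(COCc1ccc(OC)cc1)C(O)CCC(O)C(=C)COCc1ccc(OC)cc1 | intermediate
12 | triethyl orthoacetate | CCOC(C)(OCC)OCC | starting material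
13 | 3,6-bis[(1-ethoxyvinyl)oxy]-2,7-bis{[(4-methoxybenzyl)oxy]methyl}octa-1,7-diene (bis(ketene acetal)) | C=C(OCC)OC(CCC(OC(=C)OCC)C(=C)COCc1ccc(OC)cc1)C(=C)COCc1ccc(OC)cc1 | intermediate (not isolated)
14 | diethyl (4Z,8Z)-4,9-bis{[(4-methoxybenzyl)oxy]methyl}dodeca-4,8-dienedioate | CCOC(=O)CC/C(=C/CC/C=C(COCc1ccc(OC)cc1)/CCC(=O)OCC)COCc1ccc(OC)cc1 | intermediate
15 | (4Z,8Z)-4,9-bis{[(4-methoxybenzyl)oxy]methyl}dodeca-4,8-dienedial | O=CCC/C(=C/CC/C=C(COCc1ccc(OC)cc1)/CCC=O)COCc1ccc(OC)cc1 | intermediate
16 | dicyclohexyl{[(5R)-5-(prop-1-en-2-yl)cyclopent-1-en-1-yl]oxy}borane ((E)-enol borinate) | C=C(C)[C@H]1CCC=C1OB(C1CCCCC1)C1CCCCC1 | intermediate (not isolated)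
17 | O,O'-bis(dicyclohexylboryl) aldolate of 18 | C=C(C)[C@H]1CC[C@H]([C@H](OB(C2CCCCC2)C2CCCCC2)CC/C(=C/CC/C=C(COCc2ccc(OC)cc2)/CC[C@@H](OB(C2CCCCC2)C2CCCCC2)[C@H]2CC[C@H](C(=C)C)C2=O)COCc2ccc(OC)cc2)C1=O | intermediate (not isolated)
18 | (2R,2'R,5R,5'R)-2,2'-[(1R,4Z,8Z,12R)-1,12-dihydroxy-4,9-bis{[(4-methoxybenzyl)oxy]methyl}dodeca-4,8-diene-1,12-diyl]bis[5-(prop-1-en-2-yl)cyclopentan-1-one] (side chain trans to isopropenyl on each ring; anti-aldol at each end) | C=C(C)[C@H]1CC[C@H]([C@H](O)CC/C(=C/CC/C=C(COCc2ccc(OC)cc2)/CC[C@@H](O)[C@H]2CC[C@H](C(=C)C)C2=O)COCc2ccc(OC)cc2)C1=O | intermediate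
19 | O,O'-bis(diethylboryl) chelate of 18 | C=C(C)[C@H]1CC[C@H]([C@H](OB(CC)CC)CC/C(=C/CC/C=C(COCc2ccc(OC)cc2)/CC[C@@H](OB(CC)CC)[C@H]2CC[C@H](C(=C)C)C2=O)COCc2ccc(OC)cc2)C1=O | intermediate (not isolated)
20 | (1S,1'S,2R,2'R,5R,5'R)-2,2'-[(1R,4Z,8Z,12R)-1,12-dihydroxy-4,9-bis{[(4-methoxybenzyl)oxy]methyl}dodeca-4,8-diene-1,12-diyl]bis[5-(prop-1-en-2-yl)cyclopentan-1-ol] (ring OH cis to isopropenyl, trans to side chain) | C=C(C)[C@H]1CC[C@H]([C@H](O)CC/C(=C/CC/C=C(COCc2ccc(OC)cc2)/CC[C@@H](O)[C@H]2CC[C@H](C(=C)C)[C@@H]2O)COCc2ccc(OC)cc2)[C@H]1O | intermediate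
21 | (1S,1'S,2R,2'R,5R,5'R)-2,2'-[(1R,4Z,8Z,12R)-1,12-dihydroxy-4,9-bis(hydroxymethyl)dodeca-4,8-diene-1,12-diyl]bis[5-(prop-1-en-2-yl)cyclopentan-1-ol] (hexaol) | C=C(C)[C@H]1CC[C@H]([C@H](O)CC/C(=C/CC/C=C(CO)/CC[C@@H](O)[C@H]2CC[C@H](C(=C)C)[C@@H]2O)CO)[C@H]1O | intermediate
22 | (1S,1'S,2R,2'R,5R,5'R)-2,2'-[(1R,4Z,8Z,12R)-4,9-bis(chloromethyl)-1,12-dihydroxydodeca-4,8-diene-1,12-diyl]bis[5-(prop-1-en-2-yl)cyclopentan-1-ol] | C=C(C)[C@H]1CC[C@H]([C@H](O)CC/C(=C/CC/C=C(CCl)/CC[C@@H](O)[C@H]2CC[C@H](C(=C)C)[C@@H]2O)CCl)[C@H]1O | intermediate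
23 | testudinariol A: C2-symmetric; each half a (1S,2S,5R)-5-(prop-1-en-2-yl)cyclopentan-1-ol carrying at C2 a (2R)-tetrahydropyran-2-yl ring whose C5 bears a (Z)-exocyclic alkene, the two alkene carbons joined by CH2CH2 (the ring C2 descriptor changes from R in 20–22 to S only through a change of CIP priorities) | C=C(C)[C@H]1CC[C@H]([C@H]2CC/C(=C/CC/C=C3/CC[C@H]([C@H]4CC[C@H](C(=C)C)[C@@H]4O)OC3)CO2)[C@H]1O | target

**Step count**

Total: 13 steps. Longest linear sequence: 9 steps (steps 4, 6, 7, 8, 9, 10, 11, 12, 13, from 2-bromoprop-2-en-1-ol).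

**Steps most likely to fail**

1. Step 9. During amine-mediated enolisation a proton may be lost from the isopropenyl-bearing methine, which would erode that centre and pull the alkene into conjugation; facial discrimination by the remote centre may also be incomplete, giving unsymmetrical diastereomers. Fallback, setting out from 5 and rejoining the route at 16: the enolate is made regiodefined by hard, kinetic deprotonation instead. Ketone 5 is treated with LiN(i-Pr)2 in the presence of Me3SiCl (THF, −78 °C) to give the less substituted silyl enol ether, trimethyl{[(5R)-5-(prop-1-en-2-yl)cyclopent-1-en-1-yl]oxy}silane F1, whose regio- and enantiopurity can be checked before use. MeLi (THF, 0 °C) then releases lithium (5R)-5-(prop-1-en-2-yl)cyclopent-1-en-1-olate F2, and transmetalation with Cy2BCl at −78 °C gives enol borinate 16, to which dialdehyde 15 is added as in step 9.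

2. Step 6. Succinaldehyde may be enolised or oligomerised by the basic vinyllithium, and the alkoxide from the first addition may close onto the second formyl group as a lactolate and stall the second addition. Fallback, setting out from 7 (through 10) and rejoining at 11: the 1,4-dicarbonyl unit is brought in at the amide oxidation level. Succinyl chloride and MeNH(OMe)·HCl give N1,N4-dimethoxy-N1,N4-dimethylbutanediamide F3. Double Weinreb ketone synthesis with 10 (Et2O/THF, −78 °C, cold acidic quench) gives 2,7-bis{[(4-methoxybenzyl)oxy]methyl}octa-1,7-diene-3,6-dione F4, and Luche reduction (NaBH4, CeCl3·7H2O, MeOH, −78 °C) gives diol 11.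

3. Step 12. Chemoselectivity among six hydroxyl groups may be lost: sulfonium activation may spread to the secondary carbinols (oxidation or methylthiomethyl ether formation), or the double chlorination may stop halfway. Fallback, setting out from 20 and rejoining at 22: the secondary carbinols are masked before the primary ones are unveiled. Tetraol 20 is silylated (Et3SiOTf, 2,6-lutidine, CH2Cl2, −78 °C) to the tetrakis(triethylsilyl) ether of 20 F5. DDQ (CH2Cl2/pH 7 buffer, 0 °C) removes both PMB groups to give the bis(primary allylic alcohol) tetrakis(triethylsilyl) ether F6, which now has no competing hydroxyl group. MsCl, 2,4,6-collidine and LiCl in DMF at 0 °C give the bis(allylic chloride) tetrakis(triethylsilyl) ether F7, and HF·pyridine (THF/pyridine, 0 °C) removes the silyl groups to give 22, which is cyclised as in step 13.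

**Further compounds**

F1 | step 9 | trimethyl{[(5R)-5-(prop-1-en-2-yl)cyclopent-1-en-1-yl]oxy}silane | C=C(C)[C@H]1CCC=C1O[Si](C)(C)C
F2 | step 9 | lithium (5R)-5-(prop-1-en-2-yl)cyclopent-1-en-1-olate | C=C(C)[C@H]1CCC=C1O[Li]
F3 | step 6 | N1,N4-dimethoxy-N1,N4-dimethylbutanediamide | CON(C)C(=O)CCC(=O)N(C)OC
F4 | step 6 | 2,7-bis{[(4-methoxybenzyl)oxy]methyl}octa-1,7-diene-3,6-dione | C=C(COCc1ccc(OC)cc1)C(=O)CCC(=O)C(=C)COCc1ccc(OC)cc1
F5 | step 12 | tetrakis(triethylsilyl) ether of 20 | C=C(C)[C@H]1CC[C@H]([C@H](O[Si](CC)(CC)CC)CC/C(=C/CC/C=C(COCc2ccc(OC)cc2)/CC[C@@H](O[Si](CC)(CC)CC)[C@H]2CC[C@H](C(=C)C)[C@@H]2O[Si](CC)(CC)CC)COCc2ccc(OC)cc2)[C@H]1O[Si](CC)(CC)CC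
F6 | step 12 | bis(primary allylic alcohol) tetrakis(triethylsilyl) ether | C=C(C)[C@H]1CC[C@H]([C@H](O[Si](CC)(CC)CC)CC/C(=C/CC/C=C(CO)/CC[C@@H](O[Si](CC)(CC)CC)[C@H]2CC[C@H](C(=C)C)[C@@H]2O[Si](CC)(CC)CC)CO)[C@H]1O[Si](CC)(CC)CC
F7 | step 12 | bis(allylic chloride) tetrakis(triethylsilyl) ether | C=C(C)[C@H]1CC[C@H]([C@H](O[Si](CC)(CC)CC)CC/C(=C/CC/C=C(CCl)/CC[C@@H](O[Si](CC)(CC)CC)[C@H]2CC[C@H](C(=C)C)[C@@H]2O[Si](CC)(CC)CC)CCl)[C@H]1O[Si](CC)(CC)CC
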